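## Analysis of the target

Bromovulone I (24) is a halogenated marine prostanoid; prostanoid numbering is used throughout (C1 = ester carbon, C8–C12 = ring, C13–C20 = ω chain). The ring is a cyclopentenone with the C9 ketone, an endocyclic C10=C11 olefin carrying bromine on C10, and an exocyclic C7=C8 olefin (E) that runs on into the C5=C6 olefin (Z). Together these form a cross-conjugated dienone that is electrophilic at C7 and C11. The only stereocentre is C12 (R), a fully substituted allylic carbinol bearing the (Z)-oct-2-enyl chain with its skipped C14=C15 olefin. C12 sits between two sp2 ring carbons and has no neighbouring stereocentre from which it could be set by relay.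

Sensitive groups are the conjugated 5Z olefin (isomerised by acid, light and reversible conjugate addition), the α-bromoenone (reductants, palladium, soft nucleophiles) and the electron-rich 14Z olefin. The 14Z olefin rules out a late electrophilic bromination at C10.

The feature that invites the strategy is the array C8–C9(=O)–C10(Br)=C11–C12(OH)(alkyl), a 4-alkyl-4-hydroxycyclopent-2-enone. Its five carbons and the C9 oxygen map onto a 2-(hydroxymethyl)furan: the exocyclic CH2 becomes C8, furan C2–C5 become C9–C12, a 3-bromo substituent becomes C10–Br, and the C12 hydroxyl comes from water. Closing C8–C12 by 4π-electrocyclisation of an oxygenated pentadienyl cation is also the ring-forming event of the presumed biosynthesis of this prostanoid family (allene oxide to oxidopentadienyl cation). The difficulty is to form the ring, the quaternary carbinol in one absolute configuration and the C10–Br bond without ever exposing the Z olefins to bromine.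

## Retrosynthetic reasoning

**C7=C8 (24 to 13 + 19).** The cross-conjugated dienone is the most fragile part of 24, so it is made last by aldol addition of the C8 enolate of silyl ether 13 to the (Z)-enal 19, followed by E1cB elimination. The 5Z geometry is carried in with 19. The 7E geometry is expected from the eliminating enolate, where the C6 substituent avoids the C9 carbonyl oxygen. The silyl group on 13 (from 12) keeps the C12 alkoxide from opening the ring by retro-aldol cleavage during enolate chemistry.

**C8–C12 and C12–O (12 to 10), the key disconnection.** Cutting the C8–C12 bond and the C12–O bond of 12 opens the carbocycle to the aromatic furfuryl alcohol 10, an isomer of 12. The forward reaction is an oxa-Piancatelli rearrangement: ionisation, hydration at the alkyl-bearing furan carbon, ring opening and conrotatory closure. One operation must build the ring, the quaternary carbinol and the enone, with bromine already on the right carbon, and it must do so under the control of a chiral acid, because C12 is created from a planar precursor. This replaces the purchase of a chiral cyclopentenone, a relay of chirality and a separate bromination.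

**Substitution pattern of the furan (10 to 6 to 5 to 3 + 2).** The 2,3,5-pattern of 10 (carbinol next to bromine, chain at the far α-carbon) is not reachable by direct electrophilic substitution. It is reached from the 2-bromo-5-alkylfuran 6 by a base-induced halogen dance that moves bromine to C3 and places lithium at C2 for formylation. 6 comes from α-bromination of 5, and 5 from furan (3) and the allylic bromide 2, made from the commercial (Z)-alcohol 1. The ω-chain olefin is thus bought with its Z geometry.

**Enal 19 (19 to 18 to 17 to 14 + 15).** The C5=C6 bond is cut by a Z-selective Wittig reaction between the ylide of the commercial salt 14 and the protected glycolaldehyde 15. Methanolysis (ester formation and desilylation in one operation) gives 18, and a buffered oxidation gives 19 just before use.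

## Alternatives that were turned down

**Alternative 1:** the textbook route. Disconnection: C7=C8 by the same aldol condensation, and the C12 carbinol by 1,2-addition of an ω-chain organometallic to the ketone of the purchased enantiopure enone A1, anti to its silyloxy group. Desilylation and oxidation of the secondary alcohol then transpose the enone and give A2, which is brominated at C10 to reach 12. Turned down for three reasons. A (Z)-allylic organometallic adds through its γ-carbon, so an alkynyl surrogate and a later semihydrogenation would be needed. Bromination of A2 must discriminate between the enone and the electron-rich 14Z olefin (or, with an alkyne in place, the vinyl bromide must survive the semihydrogenation). And about five operations are spent to reach the stage that step 5 reaches in one. It is also the route most chemists would draw first.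

**Alternative 2:** dioxygen as the source of both ring oxygens. Disconnection: the C9=O and C12–O bonds. Forward: condensation of cyclopentadiene A3 with 19 to fulvene A4, (4+2) cycloaddition of singlet oxygen across C9/C12 to endoperoxide A5, then Kornblum–DeLaMare fragmentation (only C9 carries a hydrogen) to give 24 directly. Turned down on four grounds. Singlet oxygen adds to either face of the planar fulvene, so A5 is racemic with no handle for control. In A4 the C6 substituent should prefer to lie away from the C12 chain, which leads to the 7Z series. Singlet oxygen also attacks the diene and the skipped olefins (ene reactions). And A3 is a mixture of tautomers prone to dimerise.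

**Alternative 3:** C9–C10 by hydroacylation. Disconnection: the C9–C10 bond. Forward: intramolecular trans-hydroacylation of the 4-alkynal A6 with a cationic monovalent rhodium diphosphine complex such as [Rh(dppe)]BF4 to give A7. Turned down because C12 must first be set in an acyclic precursor by an asymmetric aldol-type addition to a ketone, which is a stereochemical problem of its own and costs several steps. The method is established for internal rather than terminal alkynes. The ring is formed without bromine, so the late bromination problem of Alternative 1 returns. And the key step forms a single C–C bond.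

Key step: step 5

## Remarks before the steps

- The cyclopentenones 12 and 13 carry the descriptor S at the carbinol carbon although this carbon is spatially identical with C12 (R) of 24. The change of descriptor comes only from the CIP priorities once C8 becomes sp2.
- Assumption: the sense of induction of the chiral acid in step 5 cannot be predicted with confidence. The route is written for the catalyst antipode that leads to (S)-12; the (R)-BINOL-derived acid stands for it, and its mirror image is equally accessible.

## Route

Step 1
Reactants: 1 (2Z)-oct-2-en-1-ol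
Product: 2 (2Z)-1-bromooct-2-ene
Conditions: CBr4, PPh3, CH2Cl2, 0 °C
Reagents that add atoms: carbon tetrabromide, BrC(Br)(Br)Br
Why: Appel bromination of a primary allylic alcohol; SN2 displacement at 0 °C should leave the Z olefin untouched and avoid allylic transposition.

Step 2
Reactants: 3 furan; 2 (2Z)-1-bromooct-2-ene
Product: 5 2-[(2Z)-oct-2-en-1-yl]furan, via furan-2-yllithium 4 (not isolated)
Conditions: n-BuLi, THF, −78 → 0 °C; then 2, −78 °C → rt
Reagents that add atoms: none
Why: α-Lithiation of furan and SN2 alkylation with a primary allylic bromide, as established for prenyl-type halides; the olefin is not involved, so its Z geometry should be kept.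

Step 3
Reactants: 5 2-[(2Z)-oct-2-en-1-yl]furan
Product: 6 2-bromo-5-[(2Z)-oct-2-en-1-yl]furan
Conditions: NBS, DMF, −20 → 0 °C, dark; used at once
Reagents that add atoms: N-bromosuccinimide, O=C1CCC(=O)N1Br
Why: Electrophilic aromatic substitution at the free α-position of a 2-alkylfuran, which is far more nucleophilic than the isolated olefin under ionic conditions.

Step 4
Reactants: 6 2-bromo-5-[(2Z)-oct-2-en-1-yl]furan
Product: 10 {3-bromo-5-[(2Z)-oct-2-en-1-yl]furan-2-yl}methanol, via 3-lithio-2-bromofuran 7 (not isolated), via 2-lithio-3-bromofuran 8 (not isolated), via furan-2-carbaldehyde 9 (not isolated)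
Conditions: LiN(iPr)2, THF, −78 °C; DMF, −78 → 0 °C; then MeOH, NaBH4, 0 °C
Reagents that add atoms: N,N-dimethylformamide, CN(C)C=O
Why: Halogen dance as known for 2-bromo-5-alkylfurans: the amide base removes H3 next to bromine, and bromine/lithium transposition gives the more stable α-lithio-β-bromofuran 8. Formylation and borohydride reduction in the same pot then give the carbinol with bromine on the adjacent ring carbon.

Step 5
Reactants: 10 {3-bromo-5-[(2Z)-oct-2-en-1-yl]furan-2-yl}methanol
Product: 12 (4S)-2-bromo-4-hydroxy-4-[(2Z)-oct-2-en-1-yl]cyclopent-2-en-1-one, via dihydrofuranol 11 (not isolated)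
Conditions: (R)-3,3'-bis(2,4,6-triisopropylphenyl)-BINOL N-triflylphosphoramide (10 mol %), H2O (3 equiv), CHCl3, 40 °C
Reagents that add atoms: water, O
Why: Proposed new method: the chiral acid should ionise the primary but 5-alkyl-stabilised furfuryl alcohol to the furan-2-ylmethyl cation, whose charge lies largely on C5 as a tertiary oxocarbenium ion; water adds there to give hemiketal 11, which opens to the 1,4-dihydroxypentadienyl cation spanning C8 to C12 (hydroxyls on C9 and C12). Thermal 4π-conrotatory electrocyclisation (Nazarov-type, the only ring closure) forms the C8–C12 bond, and loss of the proton from the C9 hydroxyl gives the enone. The closest known reactions are the oxa-Piancatelli rearrangement of 5-alkyl-2-furylcarbinols to 4-alkyl-4-hydroxycyclopentenones with achiral acids or ZnCl2, the chiral phosphoric acid-catalysed aza-Piancatelli rearrangement (same cation, an amine in place of water) and chiral Brønsted acid-catalysed Nazarov cyclisations; an enantioselective version with water on a primary carbinol has not been shown. C12 is the only new stereocentre and, because the C8 terminus is CH2, its configuration is fixed solely by the sense of conrotation, which the phosphoramide anion should control by hydrogen bonding to both hydroxyls of the cation in a contact ion pair. Regiochemistry is secured by the substrate: bromine on furan C3 can only become C10–Br and the chain-bearing C5 can only become C12, while water attack at the exocyclic carbon merely returns 10. Enantioselectivity needs the ion-paired closure to outrun any achiral background, which a non-polar solvent and a minimum of water should favour. The skipped Z olefin should not be protonated by an acid of this strength at 40 °C.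

Step 6
Reactants: 12 (4S)-2-bromo-4-hydroxy-4-[(2Z)-oct-2-en-1-yl]cyclopent-2-en-1-one
Product: 13 (4S)-2-bromo-4-[(2Z)-oct-2-en-1-yl]-4-[(trimethylsilyl)oxy]cyclopent-2-en-1-one
Conditions: 1-(trimethylsilyl)imidazole, CH2Cl2, 0 °C → rt
Reagents that add atoms: 1-(trimethylsilyl)imidazole, C[Si](C)(C)n1ccnc1
Why: Silylation of a hindered tertiary alcohol with a strong neutral silyl donor; the ether blocks retro-aldol opening of the ring (and hence loss of C12 integrity) during the enolate step.

Step 7
Reactants: 14 (4-carboxybutyl)triphenylphosphonium bromide; 15 [(tert-butyldimethylsilyl)oxy]acetaldehyde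
Product: 17 (5Z)-7-[(tert-butyldimethylsilyl)oxy]hept-5-enoic acid, via phosphorus ylide 16 (not isolated)
Conditions: NaN(SiMe3)2 (2 equiv), THF, 0 → −78 °C; then 15, −78 °C → rt; dilute aqueous HCl to pH 4
Reagents that add atoms: none
Why: Wittig olefination with a non-stabilised, salt-free ylide, which should give the Z olefin with high selectivity, as is usual for this prostaglandin-type ylide.

Step 8
Reactants: 17 (5Z)-7-[(tert-butyldimethylsilyl)oxy]hept-5-enoic acid
Product: 18 methyl (5Z)-7-hydroxyhept-5-enoate
Conditions: AcCl (0.3 equiv), MeOH, 0 °C → rt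
Reagents that add atoms: methanol, CO
Why: Methanolic HCl generated in situ effects Fischer esterification and cleaves the primary silyl ether in one operation; the conditions are too mild to ionise the primary allylic alcohol.

Step 9
Reactants: 18 methyl (5Z)-7-hydroxyhept-5-enoate
Product: 19 methyl (5Z)-7-oxohept-5-enoate
Conditions: Dess–Martin periodinane, NaHCO3, CH2Cl2, 0 °C; filtered cold and used at once
Reagents that add atoms: none
Why: Buffered Dess–Martin oxidation converts Z allylic alcohols into Z enals without acid or base strong enough to isomerise them.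

Step 10
Reactants: 13 (4S)-2-bromo-4-[(2Z)-oct-2-en-1-yl]-4-[(trimethylsilyl)oxy]cyclopent-2-en-1-one; 19 methyl (5Z)-7-oxohept-5-enoate
Product: 21 methyl (5Z)-7-{(5S)-3-bromo-2-oxo-5-[(2Z)-oct-2-en-1-yl]-5-[(trimethylsilyl)oxy]cyclopent-3-en-1-yl}-7-hydroxyhept-5-enoate (mixture of isomers at C7 and C8), via lithium enolate 20 (not isolated)
Conditions: LiN(iPr)2, THF, −78 °C; then 19, −78 °C; AcOH quench at −78 °C
Reagents that add atoms: none
Why: Kinetic α'-deprotonation at C8 (C12 has no hydrogen, so only one enolate can form) and aldol addition to the aldehyde, which is far more electrophilic than the ester at −78 °C. The new centres at C7 and C8 need no control because both are lost in step 11.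

Step 11
Reactants: 21 aldol adduct (mixture at C7 and C8)
Product: 24 bromovulone I = methyl (5Z,7E,12R,14Z)-10-bromo-12-hydroxy-9-oxoprosta-5,7,10,14-tetraen-1-oate, via C7 mesylate 22 (not isolated), via silyl ether 23 (not isolated)
Conditions: MsCl, Et3N, CH2Cl2, −20 → 0 °C; then PPTS, MeOH, 0 °C → rt
Reagents that add atoms: none
Why: Mesylation of the secondary alcohol and E1cB elimination through the C8 enolate give the exocyclic olefin; the 7E isomer should dominate because the C6 substituent avoids the C9 carbonyl oxygen in the eliminating enolate. Mild acidic methanolysis then removes the tertiary trimethylsilyl ether without touching the dienone, the ester or the 5Z olefin.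

## Compound list

1 | (2Z)-oct-2-en-1-ol | CCCCC/C=C\CO | starting material
2 | (2Z)-1-bromooct-2-ene | CCCCC/C=C\CBr | intermediate
3 | furan | c1ccoc1 | starting material
4 | furan-2-yllithium | [Li]c1ccco1 | intermediate (not isolated)
5 | 2-[(2Z)-oct-2-en-1-yl]furan | CCCCC/C=C\Cc1ccco1 | intermediate
6 | 2-bromo-5-[(2Z)-oct-2-en-1-yl]furan | CCCCC/C=C\Cc1ccc(Br)o1 | intermediate
7 | {2-bromo-5-[(2Z)-oct-2-en-1-yl]furan-3-yl}lithium | CCCCC/C=C\Cc1cc([Li])c(Br)o1 | intermediate (not isolated)
8 | {3-bromo-5-[(2Z)-oct-2-en-1-yl]furan-2-yl}lithium | CCCCC/C=C\Cc1cc(Br)c([Li])o1 | intermediate (not isolated)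
9 | 3-bromo-5-[(2Z)-oct-2-en-1-yl]furan-2-carbaldehyde | CCCCC/C=C\Cc1cc(Br)c(C=O)o1 | intermediate (not isolated)
10 | {3-bromo-5-[(2Z)-oct-2-en-1-yl]furan-2-yl}methanol | CCCCC/C=C\Cc1cc(Br)c(CO)o1 | intermediate
11 | 4-bromo-5-methylidene-2-[(2Z)-oct-2-en-1-yl]-2,5-dihydrofuran-2-ol | CCCCC/C=C\CC1(O)C=C(Br)C(=C)O1 | intermediate (not isolated)
12 | (4S)-2-bromo-4-hydroxy-4-[(2Z)-oct-2-en-1-yl]cyclopent-2-en-1-one | CCCCC/C=C\C[C@@]1(O)C=C(Br)C(=O)C1 | intermediate
13 | (4S)-2-bromo-4-[(2Z)-oct-2-en-1-yl]-4-[(trimethylsilyl)oxy]cyclopent-2-en-1-one | CCCCC/C=C\C[C@@]1(O[Si](C)(C)C)C=C(Br)C(=O)C1 | intermediate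
14 | (4-carboxybutyl)triphenylphosphonium bromide | OC(=O)CCCC[P+](c1ccccc1)(c1ccccc1)c1ccccc1.[Br-] | starting material
15 | [(tert-butyldimethylsilyl)oxy]acetaldehyde | CC(C)(C)[Si](C)(C)OCC=O | starting material
16 | sodium 5-(triphenylphosphoranylidene)pentanoate | [Na+].[O-]C(=O)CCCC=P(c1ccccc1)(c1ccccc1)c1ccccc1 | intermediate (not isolated)
17 | (5Z)-7-[(tert-butyldimethylsilyl)oxy]hept-5-enoic acid | CC(C)(C)[Si](C)(C)OC/C=C\CCCC(=O)O | intermediate
18 | methyl (5Z)-7-hydroxyhept-5-enoate | COC(=O)CCC/C=C\CO | intermediate
19 | methyl (5Z)-7-oxohept-5-enoate | COC(=O)CCC/C=C\C=O | intermediate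
20 | lithium (4S)-2-bromo-4-[(2Z)-oct-2-en-1-yl]-4-[(trimethylsilyl)oxy]cyclopenta-1,5-dien-1-olate (C8 enolate of 13) | CCCCC/C=C\C[C@@]1(O[Si](C)(C)C)C=C(Br)C(O[Li])=C1 | intermediate (not isolated)
21 | methyl (5Z)-7-{(5S)-3-bromo-2-oxo-5-[(2Z)-oct-2-en-1-yl]-5-[(trimethylsilyl)oxy]cyclopent-3-en-1-yl}-7-hydroxyhept-5-enoate, mixture at C7 and C8 | CCCCC/C=C\C[C@@]1(O[Si](C)(C)C)C=C(Br)C(=O)C1C(O)/C=C\CCCC(=O)OC | intermediate
22 | methyl (5Z)-7-{(5S)-3-bromo-2-oxo-5-[(2Z)-oct-2-en-1-yl]-5-[(trimethylsilyl)oxy]cyclopent-3-en-1-yl}-7-[(methanesulfonyl)oxy]hept-5-enoate, mixture at C7 and C8 | CCCCC/C=C\C[C@@]1(O[Si](C)(C)C)C=C(Br)C(=O)C1C(OS(C)(=O)=O)/C=C\CCCC(=O)OC | intermediate (not isolated)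
23 | methyl (5Z,7E)-7-{(5R)-3-bromo-2-oxo-5-[(2Z)-oct-2-en-1-yl]-5-[(trimethylsilyl)oxy]cyclopent-3-en-1-ylidene}hept-5-enoate | CCCCC/C=C\C[C@@]1(O[Si](C)(C)C)C=C(Br)C(=O)/C1=C/C=C\CCCC(=O)OC | intermediate (not isolated)
24 | bromovulone I, methyl (5Z,7E)-7-{(5R)-3-bromo-5-hydroxy-2-oxo-5-[(2Z)-oct-2-en-1-yl]cyclopent-3-en-1-ylidene}hept-5-enoate | CCCCC/C=C\C[C@@]1(O)C=C(Br)C(=O)/C1=C/C=C\CCCC(=O)OC | target

## Step count and risk

Total step count: 11. Longest linear sequence: 8 steps (steps 1–6, 10 and 11); the enal 19 is made in a three-step side branch (steps 7–9).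

**Step 5 (key step, proposed new method).** Three processes may defeat it:
- The primary carbinol may ionise too slowly with a chiral acid, so that ether formation and oligomerisation of the furfuryl cation take over.
- The ring-opened dienol may tautomerise to the acyclic Z-enedione instead of closing.
- The closure may occur outside the chiral ion pair, giving poor facial (torquo)selectivity and hence low enantiomeric purity at C12.

Fallback with known chemistry, setting out from 10 and returning at 12. Heating 10 with ZnCl2 in aqueous dioxane, the established conditions for 5-alkyl furylcarbinols, should give the racemic cyclopentenone F1. CBS reduction of F1 with (S)-Me-CBS oxazaborolidine and catecholborane, where the bromovinyl arm acts as the large group, should deliver hydride to the same face of C9 in both antipodes. The racemate is thereby turned into two diastereomers, the cis-diol F2 from the (S)-ketone and the trans-diol F3 from the (R)-ketone, which are separated on silica. Oxidation of F2 with MnO2 returns enantioenriched 12. This costs two steps and half of the material.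

**Step 4.** The amide base may remove a proton from the doubly activated C13 methylene (between furan and olefin) instead of H3, which would move the olefin into conjugation. The halogen dance may also stop at a mixture of lithio species, giving regioisomeric aldehydes. Fallback, setting out from 2 and returning at 10. Purchased 3-bromofuran-2-carbaldehyde F4 is reduced with NaBH4 to (3-bromofuran-2-yl)methanol F5 and silylated (TBSCl, imidazole) to the silyl ether F6. Deprotonation of the only remaining α-position (C5) with LiN(iPr)2 at −78 °C and alkylation with 2 give the chain-bearing silyl ether F7, and Bu4NF releases 10. Here the bromine is in place before the acidic methylene exists.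

**Step 10.** The Z enal may isomerise to the E enal before or during the addition, the enolate may add in conjugate fashion, or the aldol may revert on work-up. Fallback, setting out from 13 and returning at 24, in which the 5Z olefin is made last by a Wittig reaction. Enolate 20 is added to 2,2-dimethoxyacetaldehyde to give the aldol F8, and MsCl/Et3N gives the (E)-alkylidene acetal F9. Aqueous trifluoroacetic acid cleaves the acetal and the silyl ether to the enal F10. Z-selective Wittig reaction with ylide 16 gives the free acid F11, and Me3SiCHN2 gives 24.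

**Step 11.** The elimination may give a 7E/7Z mixture, triethylamine may add reversibly to the dienone and erode the 5Z geometry, and the tertiary silyl ether may be lost early, exposing the alcohol to mesylation. Fallback without an aldol or an amine base, setting out from 13 and 18 and returning at 23. Enolate 20 is sulfenylated with PhSSPh to the α-phenylthio ketone F12. 18 is converted with CBr4/PPh3 into methyl (5Z)-7-bromohept-5-enoate F13. Alkylation of F12 with F13 (NaH, THF/DMF) gives the quaternary sulfide F14, and oxidation with mCPBA at −78 °C gives the sulfoxide F15. Warming F15 in toluene causes syn-elimination toward C7, the only carbon with a β-hydrogen, to give 23, which is desilylated as in step 11.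

## Further compounds

F1 | step 5 | rac-2-bromo-4-hydroxy-4-[(2Z)-oct-2-en-1-yl]cyclopent-2-en-1-one | CCCCC/C=C\CC1(O)C=C(Br)C(=O)C1
F2 | step 5 | (1R,4S)-2-bromo-4-[(2Z)-oct-2-en-1-yl]cyclopent-2-ene-1,4-diol (cis-diol) | CCCCC/C=C\C[C@@]1(O)C=C(Br)[C@H](O)C1
F3 | step 5 | (1R,4R)-2-bromo-4-[(2Z)-oct-2-en-1-yl]cyclopent-2-ene-1,4-diol (trans-diol) | CCCCC/C=C\C[C@]1(O)C=C(Br)[C@H](O)C1
F4 | step 4 | 3-bromofuran-2-carbaldehyde | O=Cc1occc1Br
F5 | step 4 | (3-bromofuran-2-yl)methanol | OCc1occc1Br
F6 | step 4 | [(3-bromofuran-2-yl)methoxy](tert-butyl)dimethylsilane | CC(C)(C)[Si](C)(C)OCc1occc1Br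
F7 | step 4 | ({3-bromo-5-[(2Z)-oct-2-en-1-yl]furan-2-yl}methoxy)(tert-butyl)dimethylsilane | CCCCC/C=C\Cc1cc(Br)c(CO[Si](C)(C)C(C)(C)C)o1
F8 | step 10 | (4S)-2-bromo-5-(1-hydroxy-2,2-dimethoxyethyl)-4-[(2Z)-oct-2-en-1-yl]-4-[(trimethylsilyl)oxy]cyclopent-2-en-1-one, mixture at the two new centres | CCCCC/C=C\C[C@@]1(O[Si](C)(C)C)C=C(Br)C(=O)C1C(O)C(OC)OC
F9 | step 10 | (4R,5E)-2-bromo-5-(2,2-dimethoxyethylidene)-4-[(2Z)-oct-2-en-1-yl]-4-[(trimethylsilyl)oxy]cyclopent-2-en-1-one | CCCCC/C=C\C[C@@]1(O[Si](C)(C)C)C=C(Br)C(=O)/C1=C/C(OC)OC
F10 | step 10 | (2E)-2-{(5R)-3-bromo-5-hydroxy-5-[(2Z)-oct-2-en-1-yl]-2-oxocyclopent-3-en-1-ylidene}acetaldehyde | CCCCC/C=C\C[C@@]1(O)C=C(Br)C(=O)/C1=C/C=O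
F11 | step 10 | (5Z,7E)-7-{(5R)-3-bromo-5-hydroxy-5-[(2Z)-oct-2-en-1-yl]-2-oxocyclopent-3-en-1-ylidene}hept-5-enoic acid | CCCCC/C=C\C[C@@]1(O)C=C(Br)C(=O)/C1=C/C=C\CCCC(=O)O
F12 | step 11 | (4R)-2-bromo-4-[(2Z)-oct-2-en-1-yl]-5-(phenylsulfanyl)-4-[(trimethylsilyl)oxy]cyclopent-2-en-1-one, mixture at C5 | CCCCC/C=C\C[C@@]1(O[Si](C)(C)C)C=C(Br)C(=O)C1Sc1ccccc1
F13 | step 11 | methyl (5Z)-7-bromohept-5-enoate | COC(=O)CCC/C=C\CBr
F14 | step 11 | methyl (5Z)-7-{(5R)-3-bromo-2-oxo-5-[(2Z)-oct-2-en-1-yl]-1-(phenylsulfanyl)-5-[(trimethylsilyl)oxy]cyclopent-3-en-1-yl}hept-5-enoate, mixture at C1 of the ring | CCCCC/C=C\C[C@@]1(O[Si](C)(C)C)C=C(Br)C(=O)C1(C/C=C\CCCC(=O)OC)Sc1ccccc1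
F15 | step 11 | methyl (5Z)-7-{(5R)-1-(benzenesulfinyl)-3-bromo-2-oxo-5-[(2Z)-oct-2-en-1-yl]-5-[(trimethylsilyl)oxy]cyclopent-3-en-1-yl}hept-5-enoate, mixture at C1 of the ring and at sulfur | CCCCC/C=C\C[C@@]1(O[Si](C)(C)C)C=C(Br)C(=O)C1(C/C=C\CCCC(=O)OC)S(=O)c1ccccc1
A1 | alternative 1 | (4R)-4-[(tert-butyldimethylsilyl)oxy]cyclopent-2-en-1-one | O=C1C=C[C@H](O[Si](C)(C)C(C)(C)C)C1
A2 | alternative 1 | (4S)-4-hydroxy-4-[(2Z)-oct-2-en-1-yl]cyclopent-2-en-1-one | CCCCC/C=C\C[C@@]1(O)C=CC(=O)C1
A3 | alternative 2 | 2-bromo-4-[(2Z)-oct-2-en-1-yl]cyclopenta-1,3-diene | CCCCC/C=C\CC1=CC(Br)=CC1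
A4 | alternative 2 | methyl (5Z,7Z)-7-{3-bromo-5-[(2Z)-oct-2-en-1-yl]cyclopenta-2,4-dien-1-ylidene}hept-5-enoate | CCCCC/C=C\CC1=CC(Br)=C/C1=C/C=C\CCCC(=O)OC
A5 | alternative 2 | methyl (5Z,7Z)-7-{5-bromo-1-[(2Z)-oct-2-en-1-yl]-2,3-dioxabicyclo[2.2.1]hept-5-en-7-ylidene}hept-5-enoate, racemic | CCCCC/C=C\CC12C=C(Br)C(OO1)/C2=C/C=C\CCCC(=O)OC
A6 | alternative 3 | (3S)-3-[(2Z)-oct-2-en-1-yl]-3-[(trimethylsilyl)oxy]pent-4-ynal | CCCCC/C=C\C[C@@](O[Si](C)(C)C)(C#C)CC=O
A7 | alternative 3 | (4S)-4-[(2Z)-oct-2-en-1-yl]-4-[(trimethylsilyl)oxy]cyclopent-2-en-1-one | CCCCC/C=C\C[C@@]1(O[Si](C)(C)C)C=CC(=O)C1
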